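| setting | spring | dusk | Thursday's | Wednesday's |
|---|---|---|---|---|
| free monomer | 0.050 M | 0.050 M | 0.050 M | 0.050 M |
| protic impurity | 0.025 M | 0.038 M | 0.0500 M | 0.0500 M |
| initiator | 1.7 mol% | 1.7 mol% | 1.7 mol% | 1.7 mol% |
| remark | run made earlier | run made earlier |  |  |
| time |  |  | 5.0 min | 3.0 min |

| run | time / min | monomer in chains / % | free monomer / % |
|---|---|---|---|
| spring | 1.50 | 16.5 | 71.8 |
| spring | 3.00 | 36.4 | 47.1 |
| spring | 5.00 | 55.0 | 25.6 |
| spring | 6.00 | 59.0 | 17.7 |
| dusk | 0.500 | 4.0 | 89.9 |
| dusk | 1.00 | 10.1 | 78.1 |
| dusk | 2.50 | 28.6 | 51.3 |
| dusk | 6.00 | 53.6 | 14.2 |

(each reading ± 1 percentage point)

- the average divides the monomer in chains by the number of chains begun, living and dead together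
- the earlier runs were read with a standard deviation of 1 percentage point
- steps thought possible: free monomer + initiator -> living end + monomer in chains; free monomer + living end -> monomer in chains + living end; protic impurity + free monomer -> quenched substrate
- the earlier runs do not show the number of chains; that part of a forecast is a guess

- which of the two ends with the longer chains by the average number of monomer units in a chain (chains begun, living or dead) ("neither" if they lie within 10 %) (Thursday's / Wednesday's / neither)
- average number of monomer units in a chain (chains begun, living or dead) at the end, Thursday's
- average number of monomer units in a chain (chains begun, living or dead) at the end, Wednesday's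

If a chain's length is monomer in chains over chains begun, the monomer in chains comes first. Free monomer goes either into chains or to quenched substrate, and the balance gives the quenched fraction. The ratio of those two has living ends above and impurity below. So, replacing each curve by its mean, I multiplied the ratio by the equivalents of protic impurity.

spring, last reading: 1.27
dusk, last reading: 1.27
spring at 3.00 min: 1.10
early, mean of dusk at 1.00 min and spring at 1.50 min: 0.678

This growth number, a selectivity factor with the impurity divided out, rose with time in the spring run and read the same in the two runs at their last readings, at equal monomer charge and loading.

For free monomer I took the mean loss constant, ln(1/fraction left)/time, from the spring run and added the slope per equivalent of impurity between the last readings of the two runs: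

slope: 0.141 min⁻¹
free fraction: Thursday's 0.180, Wednesday's 0.381
in chains, (1 − free) × G/(G + equivalents): Thursday's 0.458, Wednesday's 0.325

Dividing by the loading, as if each initiator had begun a chain, gave 26.9 and 19.1.

That assumption was the weak link. In the spring run, growth per unit of free monomer in the first interval stood at 0.551 of its later value. I read this as the started fraction halfway through that exposure, which gives a started fraction of 0.949 for Thursday's and 0.908 for Wednesday's. My lengths became 28.4 for Thursday's and 21.0 for Wednesday's, longer on Thursday's.

The forecast named Thursday's, with 30 (26 to 36) and 23 (19 to 28), above my figures, and noted that “the chain count is partly a guess”.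

The flask gave Thursday's: 29.1 against 22.1.

    free monomer + initiator → living end + monomer in chains (k = 0.307 M⁻¹ s⁻¹)
    free monomer + living end → monomer in chains + living end, rate k2*[living end]*[free monomer] (k = 5.55 M⁻¹ s⁻¹)
    protic impurity + free monomer → quenched substrate (k = 0.0636 M⁻¹ s⁻¹)

Both flasks hold the same charge, and the difference in reading time is the main reason for the gap: with that difference taken away, Wednesday's flask stands at 29.1, not 22.1. The growth number of these flasks, at one equivalent of impurity, rises too, 1.00 at 3.00 min and 1.18 at 5.00 min, against my 1.10 and 1.27, read at 3.00 min and 6.00 min.

For Thursday's flask read at 80 s, the early number 0.678, with one equivalent of impurity, puts 0.678 of monomer in chains per unit quenched. The computed flask holds 13.0 % in chains and 19.2 % quenched, a ratio of 0.677, and its length is 11.9.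

The readings were computed for substances that don't exist, noise included.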